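**Retrosynthetic overview**
1. Feature: in ring C (the 4-hydroxy-2-pyranone), C6 carries the benzylic CH2 that leads to ring B and is bonded to O1. The C6–O1 unit is read as a former aldehyde C=O, and C2–C5 with their two oxygens as a four-carbon diene derived from an acetoacetate.
2. Key disconnection: C5–C6 and O1–C2 of a 4-methoxy-5,6-dihydro-2-pyranone, giving an ortho-aroyl arylacetaldehyde and Brassard's diene. The ring is then dehydrogenated (DDQ) and the four O-methyl groups are removed (BBr3).
3. Aldehyde ⇐ oxidative cleavage of an ortho-allyl benzophenone ⇐ Stille allylation of the ortho-bromo benzophenone ⇐ Friedel–Crafts acylation (ketone carbon–ring A bond) of 1-ethyl-3,5-dimethoxybenzene with 2-bromo-6-methoxybenzoyl chloride.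
4. Ring order: rings A (ethyl-resorcinol ring) and B are bought as benzenes; ring C is the only ring made, closed in step 6 and aromatised in step 7.

Key step: step 6

Assumption: the target has no stereocentre, so the single stereocentre arising at C6 in step 6 is carried as a racemate and removed in step 7; chiral intermediates are drawn as one enantiomer of the racemate.

**Step 1**
Reactants: 1 2-bromo-6-methoxybenzoic acid
Product: 2 2-bromo-6-methoxybenzoyl chloride
Conditions: (COCl)2, DMF (cat.), CH2Cl2, 0 °C → rt; concentrate, use crude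
Reagents that add atoms: oxalyl chloride, ClC(=O)C(=O)Cl
Why: Acyl chloride formation by nucleophilic acyl substitution via the chloroiminium species from DMF and oxalyl chloride should be clean even for this 2,6-disubstituted acid, because activation occurs at the unhindered carboxyl oxygen and the aryl bromide and methyl ether are inert.

**Step 2**
Reactants: 2 2-bromo-6-methoxybenzoyl chloride; 3 1-ethyl-3,5-dimethoxybenzene
Product: 4 (2-bromo-6-methoxyphenyl)(2-ethyl-4,6-dimethoxyphenyl)methanone
Conditions: AlCl3 (1.2 equiv), CH2Cl2, −10 → 0 °C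
Reagents that add atoms: none
Why: Friedel–Crafts acylation: the 2,6-disubstituted acyl chloride ionises readily to a slim linear acylium ion, which should attack 3 at one of its two equivalent positions para to one methoxy group and ortho to the other (C2/C6) rather than at C4 between the two methoxy groups, while low temperature and near-stoichiometric AlCl3 are chosen to avoid chelation-assisted cleavage of the methoxy groups ortho to the new ketone.

**Step 3**
Reactants: 4 (2-bromo-6-methoxyphenyl)(2-ethyl-4,6-dimethoxyphenyl)methanone; 5 allyltributylstannane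
Product: 6 (2-ethyl-4,6-dimethoxyphenyl)[2-methoxy-6-(prop-2-en-1-yl)phenyl]methanone
Conditions: Pd(PPh3)4 (cat.), PhMe, 100 °C
Reagents that add atoms: none
Why: Migita–Kosugi–Stille coupling: oxidative addition of zerovalent palladium into the C–Br bond activated by the ortho carbonyl group, allyl transfer from tin and reductive elimination should give the ortho-allyl arene, the reaction being stopped at full conversion to limit migration of the double bond into conjugation.

**Step 4**
Reactants: 7 methyl (E)-3-methoxybut-2-enoate
Product: 9 1,3-dimethoxy-1-(trimethylsilyloxy)buta-1,3-diene (Brassard's diene), via lithium dienolate 8 (not isolated)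
Conditions: LiN(i-Pr)2 (LDA), THF, −78 °C; Me3SiCl, −78 °C → rt; bulb-to-bulb distillation
Reagents that add atoms: chlorotrimethylsilane, C[Si](C)(C)Cl
Why: Kinetic γ-deprotonation of the β-methoxy crotonate gives the extended lithium dienolate, which is O-silylated to the silyl ketene acetal (the standard preparation of Brassard's diene; the ketene acetal geometry is immaterial).

**Step 5**
Reactants: 6 (2-ethyl-4,6-dimethoxyphenyl)[2-methoxy-6-(prop-2-en-1-yl)phenyl]methanone
Product: 11 2-[2-(2-ethyl-4,6-dimethoxybenzoyl)-3-methoxyphenyl]acetaldehyde, via vicinal diol 10 (not isolated)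
Conditions: OsO4 (cat.), NaIO4, 2,6-lutidine, dioxane/H2O (3:1), rt; use at once without chromatography
Reagents that add atoms: osmium tetroxide, O=[Os](=O)(=O)=O (transfers the oxygen atom; catalytic); sodium periodate, [Na+].[O-]I(=O)(=O)=O (terminal oxidant that restores OsO4)
Why: Lemieux–Johnson oxidation: OsO4 dihydroxylates the terminal alkene and NaIO4 cleaves the 1,2-diol in the same flask, the 2,6-lutidine buffer suppressing over-oxidation and acid-induced side reactions of the sensitive arylacetaldehyde, while the electron-rich ring A and the ketone are untouched.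

**Step 6**
Reactants: 11 2-[2-(2-ethyl-4,6-dimethoxybenzoyl)-3-methoxyphenyl]acetaldehyde; 9 1,3-dimethoxy-1-(trimethylsilyloxy)buta-1,3-diene
Product: 13 6-{[2-(2-ethyl-4,6-dimethoxybenzoyl)-3-methoxyphenyl]methyl}-4-methoxy-5,6-dihydro-2H-pyran-2-one (racemic), via acyclic hydroxy enoate 12 (not isolated)
Conditions: 9 (1.5 equiv), BF3·OEt2 (1.1 equiv), CH2Cl2, −78 °C; aq. NaHCO3; then K2CO3 (cat.), MeOH, rt
Reagents that add atoms: none
Why: BF3 activates the aldehyde oxygen of 11 and the terminal CH2 carbon of diene 9 attacks the aldehyde carbon in a vinylogous Mukaiyama aldol addition, forming the C5–C6 bond and, after loss of the silyl group as Me3SiF and quench, the δ-hydroxy-β-methoxy enoate 12. The closest known reaction type is the Lewis acid-promoted hetero-Diels–Alder (stepwise aldol then lactonisation) reaction of Brassard's diene with aldehydes to 6-substituted 4-methoxy-5,6-dihydro-2-pyranones. Ring C, the only ring formed, closes by 6-exo-trig attack of the C6 oxygen on the ester carbonyl (O1–C2 bond) with loss of methanol. K2CO3 in MeOH completes this closure, equilibrates any (Z)-enoate by methoxide addition–elimination, and drains any hemiketal formed reversibly between the new hydroxyl and the ketone. The C6 stereocentre is formed without control as a racemate, which is acceptable because C6 becomes sp2 in step 7. The step needs reaction at the aldehyde and not at the diaryl ketone, and addition faster than enolisation of the arylacetaldehyde: the ketone is flanked by four ortho substituents (ethyl, two methoxy groups and the CH2 arm) and twisted out of conjugation, so it is shielded, while −78 °C, excess diene and freshly made 11 keep enolisation and self-condensation behind the bimolecular addition.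

**Step 7**
Reactants: 13 6-{[2-(2-ethyl-4,6-dimethoxybenzoyl)-3-methoxyphenyl]methyl}-4-methoxy-5,6-dihydro-2H-pyran-2-one
Product: 14 6-{[2-(2-ethyl-4,6-dimethoxybenzoyl)-3-methoxyphenyl]methyl}-4-methoxy-2H-pyran-2-one
Conditions: DDQ (2 equiv), 1,4-dioxane, 100 °C
Reagents that add atoms: none
Why: DDQ dehydrogenation: hydride abstraction from C6 of the dienol tautomer of the lactone gives a 2-hydroxy-4-methoxypyrylium ion that loses a proton to the aromatic 2-pyranone (as in the known conversion of kavalactone-type 4-methoxy-5,6-dihydro-2-pyranones into 2-pyranones), the two benzylic CH2 groups being meta to the methoxy groups and on carbonyl-bearing rings and so poor hydride donors; the racemic C6 stereocentre is removed here.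

**Step 8**
Reactants: 14 6-{[2-(2-ethyl-4,6-dimethoxybenzoyl)-3-methoxyphenyl]methyl}-4-methoxy-2H-pyran-2-one
Product: 16 6-{[2-(2-ethyl-4,6-dihydroxybenzoyl)-3-hydroxyphenyl]methyl}-4-hydroxy-2H-pyran-2-one (CNP0234555.0), via tetrakis(dibromoboryl) ether 15 (not isolated)
Conditions: BBr3 (excess), CH2Cl2, −78 °C → rt; H2O
Reagents that add atoms: none
Why: Lewis acid ether cleavage: BBr3 coordinates each ether oxygen (the pyranone methoxy, a vinylogous ester, through the complexed lactone carbonyl) and bromide removes the methyl groups by SN2 displacement as MeBr, the two ethers ortho to the ketone being accelerated by chelation, and hydrolysis of the B–O bonds on quench should release the four hydroxyl groups of the achiral target.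

**Compound list**
1 | 2-bromo-6-methoxybenzoic acid | COc1cccc(Br)c1C(=O)O | starting material
2 | 2-bromo-6-methoxybenzoyl chloride | COc1cccc(Br)c1C(=O)Cl | intermediate
3 | 1-ethyl-3,5-dimethoxybenzene | CCc1cc(OC)cc(OC)c1 | starting material
4 | (2-bromo-6-methoxyphenyl)(2-ethyl-4,6-dimethoxyphenyl)methanone | CCc1cc(OC)cc(OC)c1C(=O)c1c(OC)cccc1Br | intermediate
5 | allyltributylstannane | C=CC[Sn](CCCC)(CCCC)CCCC | starting material
6 | (2-ethyl-4,6-dimethoxyphenyl)[2-methoxy-6-(prop-2-en-1-yl)phenyl]methanone | CCc1cc(OC)cc(OC)c1C(=O)c1c(OC)cccc1CC=C | intermediate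
7 | methyl (E)-3-methoxybut-2-enoate | CO/C(C)=C/C(=O)OC | starting material
8 | lithium 1,3-dimethoxybuta-1,3-dien-1-olate (lithium dienolate, not isolated) | [Li+].[O-]C(OC)=CC(=C)OC | intermediate
9 | 1,3-dimethoxy-1-(trimethylsilyloxy)buta-1,3-diene (Brassard's diene, ketene acetal geometry unspecified) | COC(=C)C=C(OC)O[Si](C)(C)C | intermediate
10 | 3-[2-(2-ethyl-4,6-dimethoxybenzoyl)-3-methoxyphenyl]propane-1,2-diol (racemate, one enantiomer drawn; not isolated) | CCc1cc(OC)cc(OC)c1C(=O)c1c(OC)cccc1C[C@@H](O)CO | intermediate
11 | 2-[2-(2-ethyl-4,6-dimethoxybenzoyl)-3-methoxyphenyl]acetaldehyde | CCc1cc(OC)cc(OC)c1C(=O)c1c(OC)cccc1CC=O | intermediate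
12 | methyl (2E)-6-[2-(2-ethyl-4,6-dimethoxybenzoyl)-3-methoxyphenyl]-5-hydroxy-3-methoxyhex-2-enoate (racemate, one enantiomer drawn; not isolated) | CCc1cc(OC)cc(OC)c1C(=O)c1c(OC)cccc1C[C@@H](O)C/C(OC)=C\C(=O)OC | intermediate
13 | 6-{[2-(2-ethyl-4,6-dimethoxybenzoyl)-3-methoxyphenyl]methyl}-4-methoxy-5,6-dihydro-2H-pyran-2-one (racemate, one enantiomer drawn) | CCc1cc(OC)cc(OC)c1C(=O)c1c(OC)cccc1C[C@@H]1CC(OC)=CC(=O)O1 | intermediate
14 | 6-{[2-(2-ethyl-4,6-dimethoxybenzoyl)-3-methoxyphenyl]methyl}-4-methoxy-2H-pyran-2-one | CCc1cc(OC)cc(OC)c1C(=O)c1c(OC)cccc1Cc1cc(OC)cc(=O)o1 | intermediate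
15 | tetrakis(dibromoboryl) ether of the target (idealised boron intermediate, not isolated) | CCc1cc(OB(Br)Br)cc(OB(Br)Br)c1C(=O)c1c(OB(Br)Br)cccc1Cc1cc(OB(Br)Br)cc(=O)o1 | intermediate
16 | 6-{[2-(2-ethyl-4,6-dihydroxybenzoyl)-3-hydroxyphenyl]methyl}-4-hydroxy-2H-pyran-2-one (CNP0234555.0) | CCc1cc(O)cc(O)c1C(=O)c1c(O)cccc1Cc1cc(O)cc(=O)o1 | target

**Step count and risks**
Total steps: 8. Longest linear sequence: 7 steps (steps 1, 2, 3, 5, 6, 7, 8 from 2-bromo-6-methoxybenzoic acid); step 4 is a one-step side branch.

Steps most likely to fail: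

Step 6. What may go wrong: BF3-induced enolisation and self-condensation of the arylacetaldehyde, or capture of the activated aldehyde by the neighbouring ketone oxygen followed by dehydration towards a 2-benzopyrylium species, may outrun attack by the diene. The fallback sets out from 11 (its reagent is made from 7) and comes back at 13, using a vinylogous Reformatsky reaction under non-acidic conditions. Radical bromination of 7 (NBS, AIBN, PhCF3, reflux) should give methyl (E)-4-bromo-3-methoxybut-2-enoate F1. Activated zinc dust in THF should convert it into the bromozinc dienolate F2, which adds through its γ-carbon to the aldehyde of 11 to give the zinc alkoxide F3. This alkoxide should lactonise onto the cis-disposed ester with loss of methanol, on warming or on work-up, to give 13.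

Step 7. What may go wrong: hydride abstraction at C6, which is neither allylic nor benzylic in 13, may be slow, so that oxidation at the benzylic methylene groups or degradation on prolonged heating competes. The fallback sets out from 4 and comes back at 14, bringing in ring C already aromatic through an aryl–CH2 coupling. Miyaura borylation of 4 (bis(pinacolato)diboron, Pd(dppf)Cl2, KOAc, dioxane, 90 °C) should give the pinacol boronate F4. 6-(Bromomethyl)-4-methoxy-2H-pyran-2-one F5 is obtained from commercial 4-methoxy-6-methyl-2H-pyran-2-one by radical bromination (NBS, AIBN, PhCF3, reflux). Suzuki–Miyaura coupling of F4 with F5 (Pd(PPh3)4, K3PO4, THF/H2O, 60 °C) should then give 14.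

Step 8. What may go wrong: cleavage of the vinylogous ester methyl group on the pyranone may be incomplete, and under the forcing conditions then needed the lactone may open or nucleophilic pyranone and resorcinol carbons may condense with the Lewis acid-activated ketone. The fallback sets out from 11 and comes back at 16, never placing a methyl group on the pyranone oxygen. Pinnick oxidation of 11 (NaClO2, NaH2PO4, 2-methylbut-2-ene, t-BuOH/H2O) should give 2-[2-(2-ethyl-4,6-dimethoxybenzoyl)-3-methoxyphenyl]acetic acid F6. Carbonyldiimidazole in THF converts it into the acyl imidazolide F7, which acylates the dianion of methyl acetoacetate (NaH, then n-BuLi, THF, −78 °C) to the 3,5-dioxo ester F8. DBU in toluene should close F8, with loss of methanol, to the 4-hydroxy-2-pyranone F9. Only the three aryl methyl ethers, two of them chelation-activated by the ketone, then need BBr3 (CH2Cl2, −78 → 0 °C; H2O), which should give 16 through the same boron intermediate 15.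

**Further compounds**
F1 | step 6 | methyl (E)-4-bromo-3-methoxybut-2-enoate | CO/C(CBr)=C/C(=O)OC
F2 | step 6 | bromozinc dienolate of methyl 3-methoxybut-2-enoate (Reformatsky reagent) | COC(C[Zn]Br)=CC(=O)OC
F3 | step 6 | bromozinc alkoxide of methyl (2E)-6-[2-(2-ethyl-4,6-dimethoxybenzoyl)-3-methoxyphenyl]-5-hydroxy-3-methoxyhex-2-enoate (racemate, one enantiomer drawn) | CCc1cc(OC)cc(OC)c1C(=O)c1c(OC)cccc1C[C@@H](O[Zn]Br)C/C(OC)=C\C(=O)OC
F4 | step 7 | (2-ethyl-4,6-dimethoxyphenyl)[2-methoxy-6-(4,4,5,5-tetramethyl-1,3,2-dioxaborolan-2-yl)phenyl]methanone | CCc1cc(OC)cc(OC)c1C(=O)c1c(OC)cccc1B1OC(C)(C)C(C)(C)O1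
F5 | step 7 | 6-(bromomethyl)-4-methoxy-2H-pyran-2-one | COc1cc(CBr)oc(=O)c1
F6 | step 8 | 2-[2-(2-ethyl-4,6-dimethoxybenzoyl)-3-methoxyphenyl]acetic acid | CCc1cc(OC)cc(OC)c1C(=O)c1c(OC)cccc1CC(=O)O
F7 | step 8 | 2-[2-(2-ethyl-4,6-dimethoxybenzoyl)-3-methoxyphenyl]-1-(1H-imidazol-1-yl)ethan-1-one | CCc1cc(OC)cc(OC)c1C(=O)c1c(OC)cccc1CC(=O)n1ccnc1
F8 | step 8 | methyl 6-[2-(2-ethyl-4,6-dimethoxybenzoyl)-3-methoxyphenyl]-3,5-dioxohexanoate | CCc1cc(OC)cc(OC)c1C(=O)c1c(OC)cccc1CC(=O)CC(=O)CC(=O)OC
F9 | step 8 | 6-{[2-(2-ethyl-4,6-dimethoxybenzoyl)-3-methoxyphenyl]methyl}-4-hydroxy-2H-pyran-2-one | CCc1cc(OC)cc(OC)c1C(=O)c1c(OC)cccc1Cc1cc(O)cc(=O)o1
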